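**Retrosynthetic overview**
- The strategy rests on the benzylic C1''H2 on C8 of ring A, which sits ortho to the free 7-OH: O7–C7–C8–C1'' is a latent ortho-quinone methide, so the C1''–C2'' bond is the one to disconnect.
- C1''–C2'' and the C2'' stereocentre come from the quinone methide of 8-(tosylmethyl)apigenin and the (S)-diarylprolinol silyl ether enamine of 5-methylhex-5-enal; the adduct is isolated as a pyran lactol.
- The isopropenyl group is grown from the lactol carbon: methyl Grignard opening, oxidation to the methyl ketone, non-basic methylenation, desilylation.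
- The sulfone comes from apigenin by C8 Mannich reaction and amine–sulfinate exchange; the aldehyde from ethyl 4-acetylbutyrate by Wittig methylenation and half-reduction.
- Ring order: rings A, B and C arrive intact in apigenin; the only ring formed is the temporary pyran lactol ring (O7, hemiacetal carbon, C2'', C1'', C8, C7), closed in step 5 and reopened in step 6.

Key step: step 5

Remark: aminomethylation of apigenin is taken to follow the C8 preference usual for 5,7-dihydroxyflavones; the position of the CH2 group in 2 is to be confirmed (HMBC from C1''H2 to C7, C8 and C8a) before the material is advanced.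

Step 1
Reactants: 1 apigenin (5,7-dihydroxy-2-(4-hydroxyphenyl)-4H-chromen-4-one)
Product: 2 8-[(dimethylamino)methyl]apigenin
Conditions: 37% aq. HCHO (1.05 equiv), 40% aq. Me2NH (1.2 equiv), MeOH–1,4-dioxane, rt → 45 °C
Reagents that add atoms: formaldehyde C=O; dimethylamine CNC
Why: Mannich aminomethylation of the phloroglucinol-type ring A, which in 5,7-dihydroxyflavones takes place at C8 ahead of C6 and far ahead of ring B, with near-stoichiometric iminium to hold back the 6,8-bis-adduct.

Step 2
Reactants: 2 8-[(dimethylamino)methyl]apigenin; 3 sodium p-toluenesulfinate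
Product: 4 8-(tosylmethyl)apigenin (8-[(4-methylphenyl)sulfonylmethyl]-5,7-dihydroxy-2-(4-hydroxyphenyl)-4H-chromen-4-one)
Conditions: 3 (4 equiv), AcOH, 90 °C
Reagents that add atoms: none
Why: Amine–sulfinate exchange of a phenolic Mannich base by elimination–addition, in which N-protonation and loss of dimethylamine give the quinone methide, the soft sulfinate captures it through sulfur at the methylene carbon, and in acid the sulfone is the sink because it can be released again only from the phenoxide.

Step 3
Reactants: 5 ethyl 4-acetylbutyrate (ethyl 5-oxohexanoate)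
Product: 6 ethyl 5-methylhex-5-enoate
Conditions: Ph3PCH3Br, KOtBu, THF, 0 °C → rt
Reagents that add atoms: methyltriphenylphosphonium bromide C[P+](c1ccccc1)(c1ccccc1)c1ccccc1.[Br-]
Why: Wittig methylenation, in which the non-stabilised ylide attacks the ketone and leaves the ester untouched.

Step 4
Reactants: 6 ethyl 5-methylhex-5-enoate
Product: 7 5-methylhex-5-enal
Conditions: i-Bu2AlH (1.05 equiv), CH2Cl2, −78 °C; MeOH, then aq. KNaC4H4O6; the volatile aldehyde is kept as a solution
Reagents that add atoms: none
Why: Half-reduction of the ester with i-Bu2AlH at −78 °C, where the tetrahedral aluminium hemiacetal persists until the quench and only then releases the aldehyde, the alkene being inert.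

Step 5
Reactants: 4 8-(tosylmethyl)apigenin; 7 5-methylhex-5-enal
Product: 11 (9R)-5,8-dihydroxy-2-(4-hydroxyphenyl)-9-(3-methylbut-3-en-1-yl)-9,10-dihydro-4H,8H-pyrano[2,3-f]chromen-4-one (lactol; epimers at the hemiacetal carbon C8), via ortho-quinone methide 8 (not isolated), via E-enamine 9 (not isolated), via open-chain aldehyde 10 (not isolated)
Conditions: (S)-2-[diphenyl(trimethylsilyloxy)methyl]pyrrolidine (20 mol %), NaHCO3 (2 equiv), 7 (3 equiv), THF–MeCN, 0 °C → rt
Reagents that add atoms: none
Why: Proposed new method: bicarbonate deprotonates the acidic 7-OH of 4 and the phenoxide expels p-toluenesulfinate to give quinone methide 8 (C7=O, C8=C1''H2; loss through the para 5-OH would give a tautomeric para-quinone methide with the same electrophilic C1''), while 7 condenses with the amine to E-enamine 9, whose nucleophilic carbon adds to C1'' in a Michael step driven by rearomatisation of ring A, and hydrolysis of the resulting iminium ion returns the catalyst and aldehyde 10. The closest known reaction type is the diarylprolinol silyl ether catalysed formal [4+2] of aldehydes with aryl-substituted ortho-quinone methides released from 2-(1-sulfonylalkyl)phenols, which gives chroman-2-ols; the extension is to an unsubstituted methylene quinone methide carried by a flavone. The single new ring (O7, hemiacetal carbon, C2'', C1'', C8, C7) closes by 6-exo-trig addition of O7 to the aldehyde carbonyl of 10. The C2'' stereocentre is set in the C–C bond formation: the diphenyl(silyloxy)methyl group shields one face of the s-trans E-enamine, and by the model that holds for Michael additions with this catalyst the (S)-amine should give the (R) configuration, which the lactol then shelters from enolisation; the hemiacetal carbon is uncontrolled and is destroyed in step 6. The step needs a single electrophilic site and chemoselectivity against self-condensation of 8: only C8 carries the leaving group, both possible quinone methides share C1'' as the electrophilic carbon, and slow release by a weak base in the presence of excess enamine keeps 8 at low concentration.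

Step 6
Reactants: 11 lactol
Product: 12 8-[(2R)-2-(1-hydroxyethyl)-5-methylhex-5-en-1-yl]apigenin (both carbinol epimers)
Conditions: MeMgBr (8 equiv), THF, −40 → 0 °C; aq. NH4Cl
Reagents that add atoms: methylmagnesium bromide C[Mg]Br
Why: Grignard addition to a lactol, in which excess reagent first turns the three acidic OH groups into magnesium salts, the lactolate opens to the 7-phenoxide aldehyde that takes up methyl faster than it enolises, and the pyranone carbonyl flanked by phenoxides stays inert; the new carbinol centre forms without control and is erased in step 8, C2'' being untouched.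

Step 7
Reactants: 12 8-[(2R)-2-(1-hydroxyethyl)-5-methylhex-5-en-1-yl]apigenin
Product: 13 7,4'-bis-O-(triisopropylsilyl) derivative of 12 (5-OH and the secondary alcohol free)
Conditions: TIPSCl (2.3 equiv), imidazole (5 equiv), DMF, 0 °C → rt
Reagents that add atoms: triisopropylsilyl chloride CC(C)[Si](Cl)(C(C)C)C(C)C
Why: Phenol-selective silylation, in which the acidic 7-OH and 4'-OH react with TIPSCl/imidazole far faster than the hindered secondary alcohol, and the 5-OH stays free because it is locked in the hydrogen bond to C4=O.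

Step 8
Reactants: 13 7,4'-bis-O-TIPS alcohol
Product: 14 7,4'-bis-O-(triisopropylsilyl)-8-[(2R)-2-acetyl-5-methylhex-5-en-1-yl]apigenin
Conditions: Dess–Martin periodinane (1.5 equiv), CH2Cl2, 0 °C → rt
Reagents that add atoms: none
Why: Dess–Martin oxidation of the secondary alcohol under non-basic conditions leaves the enolisable C2'' centre intact, and with O7 silylated the new ketone cannot close to a hemiketal.

Step 9
Reactants: 14 methyl ketone
Product: 15 7,4'-bis-O-(triisopropylsilyl)-8-[(2R)-5-methyl-2-(prop-1-en-2-yl)hex-5-en-1-yl]apigenin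
Conditions: Zn, CH2Br2, TiCl4 (pre-formed reagent, excess), THF–CH2Cl2, 0 °C → rt
Reagents that add atoms: dibromomethane BrCBr
Why: Takai–Lombardo methylenation, whose non-basic gem-dimetallic methylene reagent converts ketones but not the vinylogous ester carbonyl of the pyranone and does not enolise the α-stereocentre, an excess covering the acidic 5-OH.

Step 10
Reactants: 15 bis-silyl ether
Product: 16 8-[(2R)-5-methyl-2-(prop-1-en-2-yl)hex-5-en-1-yl]apigenin (target)
Conditions: Bu4NF (2.5 equiv), AcOH (2.5 equiv), THF, 0 °C
Reagents that add atoms: none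
Why: Fluoride cleavage of the two aryl silyl ethers with acetic acid as buffer, which avoids the strong acid that would cyclise the 7-OH onto the isopropenyl group.

**Compound list**
1 | apigenin (5,7-dihydroxy-2-(4-hydroxyphenyl)-4H-chromen-4-one) | O=c1cc(-c2ccc(O)cc2)oc2cc(O)cc(O)c12 | starting material
2 | 8-[(dimethylamino)methyl]apigenin | CN(C)Cc1c(O)cc(O)c2c(=O)cc(-c3ccc(O)cc3)oc12 | intermediate
3 | sodium p-toluenesulfinate | Cc1ccc(S(=O)[O-])cc1.[Na+] | starting material
4 | 8-(tosylmethyl)apigenin | Cc1ccc(S(=O)(=O)Cc2c(O)cc(O)c3c(=O)cc(-c4ccc(O)cc4)oc23)cc1 | intermediate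
5 | ethyl 4-acetylbutyrate (ethyl 5-oxohexanoate) | CCOC(=O)CCCC(C)=O | starting material
6 | ethyl 5-methylhex-5-enoate | C=C(C)CCCC(=O)OCC | intermediate
7 | 5-methylhex-5-enal | C=C(C)CCCC=O | intermediate
8 | ortho-quinone methide of apigenin, 5-hydroxy-2-(4-hydroxyphenyl)-8-methylidene-chromene-4,7-dione (not isolated) | C=C1C(=O)C=C(O)C2=C1OC(=CC2=O)c1ccc(O)cc1 | intermediate
9 | E-enamine of 7 and (S)-2-[diphenyl(trimethylsilyloxy)methyl]pyrrolidine (not isolated) | C=C(C)CC/C=C/N1CCC[C@H]1C(c1ccccc1)(c1ccccc1)O[Si](C)(C)C | intermediate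
10 | (2R)-2-[(apigenin-8-yl)methyl]-5-methylhex-5-enal, open-chain Michael adduct (not isolated) | C=C(C)CC[C@@H](C=O)Cc1c(O)cc(O)c2c(=O)cc(-c3ccc(O)cc3)oc12 | intermediate
11 | (9R)-5,8-dihydroxy-2-(4-hydroxyphenyl)-9-(3-methylbut-3-en-1-yl)-9,10-dihydro-4H,8H-pyrano[2,3-f]chromen-4-one (lactol, epimers at C8) | C=C(C)CC[C@@H]1Cc2c(OC1O)cc(O)c1c(=O)cc(-c3ccc(O)cc3)oc21 | intermediate
12 | 8-[(2R)-2-(1-hydroxyethyl)-5-methylhex-5-en-1-yl]apigenin (carbinol epimers) | C=C(C)CC[C@H](Cc1c(O)cc(O)c2c(=O)cc(-c3ccc(O)cc3)oc12)C(C)O | intermediate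
13 | 7,4'-bis-O-(triisopropylsilyl)-8-[(2R)-2-(1-hydroxyethyl)-5-methylhex-5-en-1-yl]apigenin | C=C(C)CC[C@H](Cc1c(O[Si](C(C)C)(C(C)C)C(C)C)cc(O)c2c(=O)cc(-c3ccc(O[Si](C(C)C)(C(C)C)C(C)C)cc3)oc12)C(C)O | intermediate
14 | 7,4'-bis-O-(triisopropylsilyl)-8-[(2R)-2-acetyl-5-methylhex-5-en-1-yl]apigenin | C=C(C)CC[C@H](Cc1c(O[Si](C(C)C)(C(C)C)C(C)C)cc(O)c2c(=O)cc(-c3ccc(O[Si](C(C)C)(C(C)C)C(C)C)cc3)oc12)C(C)=O | intermediate
15 | 7,4'-bis-O-(triisopropylsilyl)-8-[(2R)-5-methyl-2-(prop-1-en-2-yl)hex-5-en-1-yl]apigenin | C=C(C)CC[C@H](Cc1c(O[Si](C(C)C)(C(C)C)C(C)C)cc(O)c2c(=O)cc(-c3ccc(O[Si](C(C)C)(C(C)C)C(C)C)cc3)oc12)C(=C)C | intermediate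
16 | 8-[(2R)-5-methyl-2-(prop-1-en-2-yl)hex-5-en-1-yl]apigenin (CNP0187326.1) | C=C(C)CC[C@H](Cc1c(O)cc(O)c2c(=O)cc(-c3ccc(O)cc3)oc12)C(=C)C | target

**Step count and risks**

Total step count: 10. Longest linear sequence: 8 steps (steps 1, 2, 5–10 from apigenin; equally steps 3–10 from ethyl 4-acetylbutyrate).

Steps most likely to fail:

1. Step 5 (proposed new method). The unsubstituted quinone methide may be consumed by condensation with ring A of a second flavone or by N-alkylation of the catalyst before the enamine reaches it, and an uncatalysed or warm pathway would erode the facial selectivity. Fallback, setting out from 2 and 7 and returning at 14: aldehyde 7 is condensed with morpholine (K2CO3, then distillation) to give 4-[(1E)-5-methylhexa-1,5-dien-1-yl]morpholine F1. Heating 2 with F1 in 1,4-dioxane at reflux expels dimethylamine, and the thermally formed quinone methide 8 is captured in the classical inverse-demand hetero-Diels–Alder reaction of phenolic Mannich bases with enamines to give the racemic 8-morpholino aminal F2. Hydrolysis with dilute aqueous AcOH in THF gives the racemic lactol F3. This is taken through the operations of steps 6, 7 and 8 as the racemic diol F4, the racemic bis-silyl alcohol F5 and the racemic ketone F6. F6 is resolved by preparative HPLC on an amylose carbamate chiral stationary phase, and the (R)-enantiomer is 14.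

2. Step 6. Precipitation of the polymagnesium phenoxides may stop the lactol from opening, deprotonation of the open aldehyde may return racemised lactol, and prolonged exposure may lead to addition at the pyranone. Fallback, setting out from 11 and returning at 14: Wittig methylenation of the lactol (Ph3PCH3Br, KOtBu in excess, THF, 0 °C → rt) gives 8-[(2R)-2-ethenyl-5-methylhex-5-en-1-yl]apigenin F7. Silylation as in step 7 gives its 7,4'-bis-O-TIPS ether F8, which blocks oxypalladation by O7. Tsuji–Wacker oxidation (PdCl2 cat., CuCl, O2, DMF–H2O, rt) then converts the monosubstituted vinyl group, in preference to the 1,1-disubstituted alkene, into the methyl ketone 14.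

3. Step 9. The 5-OH/C4=O chelate may sequester the titanium reagent and stall the methylenation, and Lewis-acid-induced loss of the 7-O-silyl group would open the way to cyclisation onto the ketone. Fallback, setting out from 14 and returning at 15: Peterson olefination. Addition of Me3SiCH2Li/CeCl3 (THF, −78 °C), whose low basicity avoids enolisation, gives the β-hydroxysilane F9, which no longer has an epimerisable centre. Syn-elimination with KH (THF, 0 °C → rt) gives 15.

**Further compounds**
F1 | step 5 | 4-[(1E)-5-methylhexa-1,5-dien-1-yl]morpholine | C=C(C)CC/C=C/N1CCOCC1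
F2 | step 5 | racemic 5-hydroxy-2-(4-hydroxyphenyl)-9-(3-methylbut-3-en-1-yl)-8-(morpholin-4-yl)-9,10-dihydro-4H,8H-pyrano[2,3-f]chromen-4-one | C=C(C)CCC1Cc2c(OC1N1CCOCC1)cc(O)c1c(=O)cc(-c3ccc(O)cc3)oc21
F3 | step 5 | racemic lactol (racemate of 11) | C=C(C)CCC1Cc2c(OC1O)cc(O)c1c(=O)cc(-c3ccc(O)cc3)oc21
F4 | step 5 | racemic 8-[2-(1-hydroxyethyl)-5-methylhex-5-en-1-yl]apigenin (racemate of 12) | C=C(C)CCC(Cc1c(O)cc(O)c2c(=O)cc(-c3ccc(O)cc3)oc12)C(C)O
F5 | step 5 | racemic 7,4'-bis-O-TIPS alcohol (racemate of 13) | C=C(C)CCC(Cc1c(O[Si](C(C)C)(C(C)C)C(C)C)cc(O)c2c(=O)cc(-c3ccc(O[Si](C(C)C)(C(C)C)C(C)C)cc3)oc12)C(C)O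
F6 | step 5 | racemic 7,4'-bis-O-TIPS methyl ketone (racemate of 14) | C=C(C)CCC(Cc1c(O[Si](C(C)C)(C(C)C)C(C)C)cc(O)c2c(=O)cc(-c3ccc(O[Si](C(C)C)(C(C)C)C(C)C)cc3)oc12)C(C)=O
F7 | step 6 | 8-[(2R)-2-ethenyl-5-methylhex-5-en-1-yl]apigenin | C=C(C)CC[C@H](Cc1c(O)cc(O)c2c(=O)cc(-c3ccc(O)cc3)oc12)C=C
F8 | step 6 | 7,4'-bis-O-(triisopropylsilyl)-8-[(2R)-2-ethenyl-5-methylhex-5-en-1-yl]apigenin | C=C(C)CC[C@H](Cc1c(O[Si](C(C)C)(C(C)C)C(C)C)cc(O)c2c(=O)cc(-c3ccc(O[Si](C(C)C)(C(C)C)C(C)C)cc3)oc12)C=C
F9 | step 9 | 7,4'-bis-O-(triisopropylsilyl)-8-[(2R)-2-[2-hydroxy-1-(trimethylsilyl)propan-2-yl]-5-methylhex-5-en-1-yl]apigenin (carbinol epimers) | C=C(C)CC[C@H](Cc1c(O[Si](C(C)C)(C(C)C)C(C)C)cc(O)c2c(=O)cc(-c3ccc(O[Si](C(C)C)(C(C)C)C(C)C)cc3)oc12)C(C)(O)C[Si](C)(C)C
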